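Begin with a division. One closed flask, theta, has been followed at 25 °C and is asked about at 40 min; an earlier flask, epsilon, differs from it in its free catalyst.

in all of them: starting material 21 mM; coupling partner 18.9 mM; temperature 25 °C

| flask | free catalyst | remark | time |
|---|---|---|---|
| theta | 0.53 mM | the very flask that is asked about, followed so far |  |
| epsilon | 0.36 mM | run made earlier |  |
| flask | 0.53 mM |  | 40 min |

theta run (percent of the starting material charged)

| time / min | target / % | starting material / % |
|---|---|---|
| 3.00 | 34.9 | 60.9 |
| 6.00 | 56.5 | 38.7 |
| 10.0 | 64.6 | 21.5 |
| 15.0 | 67.9 | 15.5 |
| 20.0 | 65.4 | 14.4 |
| 25.0 | 66.4 | 10.5 |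

epsilon run (percent of the starting material charged)

| time / s | target / % | starting material / % |
|---|---|---|
| 10.0 | 0.4 | 98.5 |
| 12.0 | 0.1 | 98.9 |
| 25.0 | 3.6 | 95.7 |
| 40.0 | 4.7 | 92.7 |
| 50.0 | 5.9 | 90.5 |
| 60.0 | 9.0 | 91.5 |
| 80.0 | 12.6 | 85.9 |

(scatter of a reading: 1 percentage point)

- ochre: at 40 min raise the temperature by 20 K, then wait 12 min
- red: change nothing and wait 12 min more
- green: at 40 min take out 90% of the by-product then present, then wait 12 min
- amber: at 40 min add coupling partner, 100% of the amount charged, then wait 12 min
- blue: at 40 min add free catalyst, 100% of the amount charged, then wait 12 min

- what is added takes up no volume worth counting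
- the earlier runs do not show what temperature does; that part of a forecast is a guess

- target, in percent of the starting material first charged, at 40 min
- the option that brings most further target ("none" if no option brings more than 2 percentage points) (ochre / red / green / amber / blue / none)
- target present, in percent of the starting material first charged, after ochre
- target present, in percent of the starting material first charged, after green

Two theta readings seem not to go together. From 15.0 min to 25.0 min starting material falls from 15.5% to 10.5%, yet target goes from 67.9% to 66.4%, no rise beyond the scatter. At the last reading we reckon:

reacted starting material = 89.5%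

reacted but not seen as target = 23.1%

Coupling partner is charged in smaller amount than starting material, so we take it as the limiting reagent and assume that each reacted starting material costs one coupling partner, whatever it becomes. This gives the partner ceiling, the share of the starting material that the coupling partner can carry through:

[coupling partner] charged / [starting material] charged = 90.0%

By the last reading, reacted starting material stands close to that ceiling. So we read the ceiling as a limit on what reacts, not on target, and the contradiction clears: target is a share of the reacted amount, 74.2% at the last reading.

The catalyst is a small correction. If each catalyst unit ties up one starting material without partner, a further 2.52% goes, and free starting material ends at 7.48%.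

Our own reckoning takes the mean of the target readings from 15.0 min to 25.0 min, 66.6%, for 40 min and after green. Amber lifts the ceiling and opens the remainder, which at the same share brings 7.4 percentage points. Red, green and blue leave the ceiling where it stands. Ochre does too, but it could move the share, and the runs do not show temperature.

The forecast gives 65.5% now, amber as best, 65% after ochre and 66% after green, holding that “More partner could convert most of the remainder”.

Theta gives 67.4%, and 67.7% after green. Amber brings 7.5 points, but ochre brings 15 points, reaching 81.9%.

    coupling partner + catalyst intermediate A → catalyst intermediate B (k = 88.0 /M/s, Ea = 41.0 kJ/mol)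
    catalyst intermediate C ⇌ free catalyst + target (K = 0.0350 M, k = 0.510 /s, Ea = 62.0 kJ/mol, ΔH = −4.00 kJ/mol)
    catalyst intermediate B ⇌ by-product + catalyst intermediate C (K = 0.0310 M, k = 0.140 /s, Ea = 68.0 kJ/mol, ΔH = −47.0 kJ/mol)
    target + free catalyst ⇌ isomer of the product + free catalyst, rate k4*[free catalyst]*[target] forward; the back reaction follows from the equilibrium constant (K = 0.320, k = 4.70 /M/s, Ea = 53.0 kJ/mol, ΔH = −52.0 kJ/mol)
    starting material + free catalyst ⇌ catalyst intermediate A (K = 37.0 /M, k = 150 /M/s, Ea = 44.0 kJ/mol, ΔH = −41.0 kJ/mol)
    starting material + free catalyst → spent catalyst (k = 0.150 /M/s, Ea = 64.0 kJ/mol)
    (constants at 25 °C)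

Theta has not quite come to rest. At ten times the time, 400 min, target moves from 67.4% to 68.2%, while free starting material goes from 9.51% to 7.54%, the reckoned end, and spent catalyst from 45.5% to 97.6%. Target and isomer of the product then sum to 90.0%, at the ceiling. A neighbour charged with 53 mM of starting material has the ceiling 35.7%, and at 40.0 min, with coupling partner at 0%, its target and isomer of the product sum to 35.7%.

(The readings come from a simulation from invented constants.)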